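A ratio opened the meeting: this flask holds 1.20 equiv of X, and the members asked what each used L costs in X.

| setting | beta | gamma | flask |
|---|---|---|---|
| L | 0.10 M | 0.10 M | 0.10 M |
| X | 1.2 equiv | 2.4 equiv | 1.20 equiv |
| remark | the very flask that is asked about, followed so far | run made earlier |  |
| time |  |  | 4.0 d |

beta run (percent of the L charged)

| time / h | L / % | E / % | Z / % |
|---|---|---|---|
| 1.50 | 44.7 | 29.2 | 0.9 |
| 3.00 | 27.4 | 38.3 | 2.2 |
| 5.00 | 16.4 | 43.8 | 3.0 |
| 6.00 | 14.4 | 44.7 | 2.6 |
| 8.00 | 11.3 | 46.5 | 2.8 |

gamma run (percent of the L charged)

| time / d | L / % | E / % | Z / % |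
|---|---|---|---|
| 0.625 | 0.3 | 52.2 | 1.9 |
| 1.04 | 0.5 | 52.3 | 0.8 |
| 1.67 | 0.1 | 51.9 | 0.7 |
| 2.50 | 0 | 52.8 | 0.5 |
| 3.00 | 0.2 | 52.6 | 0.4 |

(standard deviation of a reading: 0.3 percentage points)

- which holds at 4.0 d: what has brought the reaction to rest, or that it has not come to rest (all of L has reacted / forward and back rates have come level / X has run out first / it is still moving)
- conversion of L at 4.0 d
- amount of E at 4.0 d, in percent of the L charged

- the reaction counts as stopped when no species that holds the L changes by six tenths of a point or more over the second half of the time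

One member read the beta run, which is this flask followed so far. Between the early readings, with L near 35.0%, the decay rate of L per unit L was 0.326 h⁻¹. Later, with L near 13.6%, it was 0.124 h⁻¹. She took this rate to follow the X left, and the X left to be the charge less a steady price per L used. The two rates then give 1.21 X used per L used, a reading that carries the scatter.

At that price the charge pays for 99.5% of L, so she named X the limiting reagent. The late decay time, 8.05 h, is shorter than the time asked, so she expected rest by then. E takes 52.4% of the L used in beta's last reading, so she put E near 52.1%.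

The forecast was then tabled: forward and back rates have come level, conversion 98%, E 51.5%. It set the price at 1.1 and said “X therefore should not run out”. The two part on what stops the flask.

The flask gives: X has run out first, with conversion 96.5% and E 50.5%.

    L + X → Q (k = 3.00 M⁻¹ h⁻¹)
    L + X → E (k = 3.30 M⁻¹ h⁻¹)
    Q → D (k = 0.130 h⁻¹)
    X + D → Z (k = 20.0 M⁻¹ h⁻¹)
    D ⇌ J (K = 6.60, k = 0.590 h⁻¹)
    Z → G (k = 0.580 h⁻¹)

At 4.00 d the flask keeps 0.0076% of its X. Its price at that end is 1.24. In a neighbour flask, charged with 0.720 equiv of X, the price read from beta pays for 59.7% of L. That flask, its X at 0%, stands at 66.6%, a price of 1.08.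

The readings come from a simulation from invented constants; the scatter is artificial.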